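Ring A is not taken from an arene. Its contiguous atoms C8a(–O1), C8(–prenyl) and C7(–OMe) are C1, C2 and C3 of symmetric 2-prenylcyclohexane-1,3-dione, so the prenyl position is unambiguous. The key step joins the α′-lithium enolate of 3-methoxy-2-prenylcyclohex-2-enone to an (E)-3-methoxy-2-(2,4,5-trimethoxyphenyl)acryloyl unit at C4–C4a and, on acid quench, closes the pyranone ring C through O1–C2 with loss of methanol. The acyl partner is used as its acid chloride so that attack at the acyl carbon outruns addition at the β-carbon. One dehydrogenation across C5–C6 then aromatises ring A.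

Key step: step 7

Remark: the target has no stereocentre and no stereogenic double bond (the prenyl terminus carries two methyl groups), so it is one achiral compound and no step has to control configuration.
Remark: the three starting materials are taken as purchased; the E geometry drawn for the β-methoxyacrylate intermediates is the expected one but is not needed, because it is erased when the pyranone forms.

Step 1
Reactants: 1 cyclohexane-1,3-dione; 2 prenyl bromide (1-bromo-3-methylbut-2-ene)
Product: 3 2-(3-methylbut-2-enyl)cyclohexane-1,3-dione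
Conditions: 1 (1.3 equiv), aq. KOH (1.3 equiv), H2O, 0 °C; 2 (1.0 equiv), rt
Reagents that add atoms: none
Why: In water the fully ionised dione is hydrogen-bonded at oxygen, so the soft allylic bromide should be attacked by C2 of the symmetric enolate (SN2 C-alkylation of a cyclic 1,3-dione), and the excess of dione keeps double alkylation low.

Step 2
Reactants: 3 2-(3-methylbut-2-enyl)cyclohexane-1,3-dione
Product: 4 3-methoxy-2-(3-methylbut-2-enyl)cyclohex-2-en-1-one
Conditions: Me2SO4 (1.2 equiv), K2CO3 (1.5 equiv), acetone, reflux
Reagents that add atoms: dimethyl sulfate, COS(=O)(=O)OC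
Why: O-Alkylation of the 2-substituted dione enolate by the hard electrophile dimethyl sulfate should give the vinylogous ester, the two carbonyl groups being equivalent so that only one enol ether can form, and base-only conditions avoid acid-promoted addition of the enol to the prenyl alkene.

Step 3
Reactants: 5 2,4,5-trimethoxyphenylacetic acid
Product: 6 methyl 2-(2,4,5-trimethoxyphenyl)acetate
Conditions: MeOH, cat. H2SO4, reflux
Reagents that add atoms: methanol, CO
Why: Fischer esterification driven by the solvent excess of methanol, to which the aryl methyl ethers are inert.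

Step 4
Reactants: 6 methyl 2-(2,4,5-trimethoxyphenyl)acetate
Product: 8 methyl (E)-3-methoxy-2-(2,4,5-trimethoxyphenyl)prop-2-enoate, via sodium enolate 7 (not isolated)
Conditions: NaH, HCO2Me, THF, 0 °C → rt; then Me2SO4, DMF co-solvent, rt
Reagents that add atoms: methyl formate, COC=O; dimethyl sulfate, COS(=O)(=O)OC
Why: Crossed Claisen condensation of the benzylic ester enolate with non-enolisable methyl formate is driven by formation of the stabilised enolate 7, which dimethyl sulfate should alkylate on oxygen to the E β-methoxyacrylate.

Step 5
Reactants: 8 methyl (E)-3-methoxy-2-(2,4,5-trimethoxyphenyl)prop-2-enoate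
Product: 9 (E)-3-methoxy-2-(2,4,5-trimethoxyphenyl)prop-2-enoic acid
Conditions: LiOH·H2O (3 equiv), THF/MeOH/H2O, 40 °C; then 1 M HCl to pH 3, 0 °C
Reagents that add atoms: lithium hydroxide, [Li+].[OH-]
Why: Saponification (acyl–oxygen cleavage by hydroxide) should leave the push–pull enol ether intact, since β-alkoxyacrylates tolerate aqueous base and a brief cold acidification to pH 3.

Step 6
Reactants: 9 (E)-3-methoxy-2-(2,4,5-trimethoxyphenyl)prop-2-enoic acid
Product: 10 (E)-3-methoxy-2-(2,4,5-trimethoxyphenyl)prop-2-enoyl chloride
Conditions: (COCl)2 (1.2 equiv), cat. DMF, CH2Cl2, 0 °C → rt; evaporate, use at once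
Reagents that add atoms: oxalyl chloride, ClC(=O)C(=O)Cl
Why: DMF-catalysed chlorination with oxalyl chloride (Vilsmeier-type activation) converts the acid to its chloride at or below room temperature, conditions under which β-alkoxyacryloyl chlorides are stable enough to be used crude.

Step 7
Reactants: 4 3-methoxy-2-(3-methylbut-2-enyl)cyclohex-2-en-1-one; 10 (E)-3-methoxy-2-(2,4,5-trimethoxyphenyl)prop-2-enoyl chloride
Product: 13 7-methoxy-8-(3-methylbut-2-enyl)-3-(2,4,5-trimethoxyphenyl)-5,6-dihydro-4H-chromen-4-one, via lithium enolate 11 (not isolated), via diketone enol 12 (not isolated)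
Conditions: LDA (2.0 equiv), 4 (2.1 equiv), THF, −78 °C; then 10 (1.0 equiv), −78 °C; then TFA (8 equiv), −78 → 0 °C
Reagents that add atoms: none
Why: LDA at −78 °C removes the α′ proton (C6) of the cross-conjugated vinylogous ester under kinetic control, and the lithium enolate 11 attacks the acyl carbon of 10 with loss of chloride (C4–C4a), the second equivalent of enolate deprotonating the more acidic β-diketone 12 as it forms. On acidification the ring-enol oxygen of 12 adds to the β-carbon of the protonated β-methoxy enone and methanol is expelled (O1–C2), a 6-endo-trig oxa-Michael addition–elimination that closes the pyranone ring. The closest known reaction type is the γ-pyranone annulation of ketone lithium enolates with β-alkoxyacryloyl chlorides followed by acid treatment, joined here to the known α′-acylation of 3-alkoxycyclohexenone enolates. No stereocentre is created, since the only sp3 centre formed in passing (C4a in the keto tautomer of 12) is planar in the enol and in 13. The step needs α′- rather than γ-deprotonation (kinetic amide base at low temperature), attack at the acyl carbon rather than through enolate oxygen or at the β-carbon (the acid chloride is far more electrophilic at carbonyl than at its donor-substituted β-carbon, lithium in THF favours C-acylation, and any enol ester passes its acyl group on to remaining enolate), and closure onto the acryloyl unit rather than onto the prenyl alkene (brief anhydrous TFA at or below 0 °C activates the β-methoxy enone only and leaves the C7 enol ether unhydrolysed).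

Step 8
Reactants: 13 7-methoxy-8-(3-methylbut-2-enyl)-3-(2,4,5-trimethoxyphenyl)-5,6-dihydro-4H-chromen-4-one
Product: 14 prebarbigerone, 7-methoxy-8-(3-methylbut-2-enyl)-3-(2,4,5-trimethoxyphenyl)-4H-chromen-4-one
Conditions: DDQ (1.05 equiv), toluene, 0 °C → rt
Reagents that add atoms: none
Why: Quinone dehydrogenation of a cyclohexa-1,3-diene, in which hydride abstraction from C5 gives a cation stabilised by O1 and the C7 methoxy group and loss of the C6 proton aromatises ring A, should be fast enough with about one equivalent of DDQ at or below room temperature to spare the prenyl group and the aryl ethers.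

Compound list
1 | cyclohexane-1,3-dione | O=C1CCCC(=O)C1 | starting material
2 | prenyl bromide (1-bromo-3-methylbut-2-ene) | CC(C)=CCBr | starting material
3 | 2-(3-methylbut-2-enyl)cyclohexane-1,3-dione | CC(C)=CCC1C(=O)CCCC1=O | intermediate
4 | 3-methoxy-2-(3-methylbut-2-enyl)cyclohex-2-en-1-one | COC1=C(CC=C(C)C)C(=O)CCC1 | intermediate
5 | 2,4,5-trimethoxyphenylacetic acid | COc1cc(OC)c(CC(=O)O)cc1OC | starting material
6 | methyl 2-(2,4,5-trimethoxyphenyl)acetate | COC(=O)Cc1cc(OC)c(OC)cc1OC | intermediate
7 | sodium enolate of methyl 3-oxo-2-(2,4,5-trimethoxyphenyl)propanoate (delocalised, drawn in its carbanion form) | [Na+].COC(=O)[C-](C=O)c1cc(OC)c(OC)cc1OC | intermediate (not isolated)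
8 | methyl (E)-3-methoxy-2-(2,4,5-trimethoxyphenyl)prop-2-enoate | CO/C=C(/C(=O)OC)c1cc(OC)c(OC)cc1OC | intermediate
9 | (E)-3-methoxy-2-(2,4,5-trimethoxyphenyl)prop-2-enoic acid | CO/C=C(/C(=O)O)c1cc(OC)c(OC)cc1OC | intermediate
10 | (E)-3-methoxy-2-(2,4,5-trimethoxyphenyl)prop-2-enoyl chloride | CO/C=C(/C(=O)Cl)c1cc(OC)c(OC)cc1OC | intermediate
11 | lithium 5-methoxy-6-(3-methylbut-2-enyl)cyclohexa-1,5-dien-1-olate (α′-enolate of 4) | [Li+].COC1=C(CC=C(C)C)C([O-])=CCC1 | intermediate (not isolated)
12 | 3-methoxy-6-[(E)-3-methoxy-2-(2,4,5-trimethoxyphenyl)prop-2-enoyl]-2-(3-methylbut-2-enyl)cyclohex-2-en-1-one, drawn as its ring enol | COC1=C(CC=C(C)C)C(O)=C(CC1)C(=O)/C(=C/OC)c1cc(OC)c(OC)cc1OC | intermediate (not isolated)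
13 | 7-methoxy-8-(3-methylbut-2-enyl)-3-(2,4,5-trimethoxyphenyl)-5,6-dihydro-4H-chromen-4-one | COC1=C(CC=C(C)C)C2=C(CC1)C(=O)C(c1cc(OC)c(OC)cc1OC)=CO2 | intermediate
14 | prebarbigerone, 7-methoxy-8-(3-methylbut-2-enyl)-3-(2,4,5-trimethoxyphenyl)-4H-chromen-4-one | COc1cc(OC)c(-c2coc3c(CC=C(C)C)c(OC)ccc3c2=O)cc1OC | target

Total step count: 8
Longest linear sequence: 6 steps (steps 3 to 8, from 5); the other branch (steps 1, 2, 7, 8) has 4.

Steps most likely to fail

1. Step 7. The enolate may react through oxygen, or add to the β-carbon of the acryloyl unit with loss of methoxide, which after closure onto the acyl group would lead into the isomeric pyran-2-one series. Proton transfer from the acidic product may also stall the acylation. The fallback sets out from 5 and from enolate 11 (made from 4) and returns at 13. It builds the same ring by the deoxybenzoin and one-carbon route to isoflavones, transposed to the dihydro series, so the acyl donor has no second electrophilic site. Acid 5 is treated with benzotriazole and SOCl2 in CH2Cl2 to give 1-(1H-benzotriazol-1-yl)-2-(2,4,5-trimethoxyphenyl)ethan-1-one F1, a C-selective acyl donor. Enolate 11 (2 equiv, THF, −78 °C) is acylated by it to 3-methoxy-2-(3-methylbut-2-enyl)-6-[2-(2,4,5-trimethoxyphenyl)acetyl]cyclohex-2-en-1-one F2. DMF dimethyl acetal in toluene at 80 °C condenses at the benzylic methylene to give 6-[(E)-3-(dimethylamino)-2-(2,4,5-trimethoxyphenyl)prop-2-enoyl]-3-methoxy-2-(3-methylbut-2-enyl)cyclohex-2-en-1-one F3. Warming with acetic acid closes O1–C2 with loss of dimethylamine to give 13.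

2. Step 8. Hydride abstraction may occur at the prenyl methylene (doubly allylic in 13, benzylic and allylic in 14) instead of, or after, the ring dehydrogenation, so that the side chain is oxidised. The fallback sets out from 13 and returns at 14, and uses no hydride acceptor. LiHMDS in THF at −78 °C removes a C6 proton, the only enolisable site, conjugated to the C4 carbonyl through C7=C8 and C8a=C4a. PhSeCl should trap the extended enolate at its α-carbon to give racemic 7-methoxy-8-(3-methylbut-2-enyl)-4a-(phenylselanyl)-3-(2,4,5-trimethoxyphenyl)-4a,5-dihydro-4H-chromen-4-one F4. Oxidation with H2O2 and pyridine in CH2Cl2 at 0 °C is followed by syn-elimination of the selenoxide toward C5, which aromatises ring A. Selenation at C6 instead would lead to the same arene.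

3. Step 1. O-Alkylation and a second C-alkylation of the ambident enolate may erode the supply of the monoalkylated dione. The fallback sets out from 2 and returns at 3. Purchased 1,3-dimethoxybenzene is reduced (Li, NH3, t-BuOH, −78 °C; Birch reduction) to 1,5-dimethoxycyclohexa-1,4-diene F5. t-BuLi in THF at −78 °C lithiates the methylene between the two enol ether carbons, and 2 alkylates it to 1,5-dimethoxy-6-(3-methylbut-2-enyl)cyclohexa-1,4-diene F6, in which only one C-alkylation is possible. Brief hydrolysis with 1 M HCl in acetone at room temperature unmasks both ketones to give 3.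

Further compounds
F1 | step 7 | 1-(1H-benzotriazol-1-yl)-2-(2,4,5-trimethoxyphenyl)ethan-1-one | COc1cc(OC)c(CC(=O)n2nnc3ccccc32)cc1OC
F2 | step 7 | 3-methoxy-2-(3-methylbut-2-enyl)-6-[2-(2,4,5-trimethoxyphenyl)acetyl]cyclohex-2-en-1-one, drawn as its ring enol | COC1=C(CC=C(C)C)C(O)=C(CC1)C(=O)Cc1cc(OC)c(OC)cc1OC
F3 | step 7 | 6-[(E)-3-(dimethylamino)-2-(2,4,5-trimethoxyphenyl)prop-2-enoyl]-3-methoxy-2-(3-methylbut-2-enyl)cyclohex-2-en-1-one, drawn as its ring enol | COC1=C(CC=C(C)C)C(O)=C(CC1)C(=O)/C(=C/N(C)C)c1cc(OC)c(OC)cc1OC
F4 | step 8 | 7-methoxy-8-(3-methylbut-2-enyl)-4a-(phenylselanyl)-3-(2,4,5-trimethoxyphenyl)-4a,5-dihydro-4H-chromen-4-one, racemic at C4a | COC1=CCC2([Se]c3ccccc3)C(=O)C(c3cc(OC)c(OC)cc3OC)=COC2=C1CC=C(C)C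
F5 | step 1 | 1,5-dimethoxycyclohexa-1,4-diene | COC1=CCC=C(OC)C1
F6 | step 1 | 1,5-dimethoxy-6-(3-methylbut-2-enyl)cyclohexa-1,4-diene | COC1=CCC=C(OC)C1CC=C(C)C
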